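**Plan**

- Retrosynthesis first opens the pyranone at O2–C1 and C3–C4 (enol lactonisation after acylation of a C4 benzylic anion with a hexanoyl unit), leaving a ring A o-toluate.
- Ring A is then cut at C6–C7, C8–C8a and C5–C6. It is a resorcinol monoaryl ether (C6–OH meta to C8–OAr) with carbon substituents on C8a and C4a, which is what a 2,3-disubstituted cyclobutenone and an alkynyl ether assemble, so the hindered C8–O bond can be made beforehand on an sp carbon.
- The C1 carbon travels as a CH2OSi group on C2 of the cyclobutenone and C4 as its C3 methyl, so no electrophilic substitution has to choose between C5, C8a and the electron-rich ring B.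
- Forward: ring B phenol from olivetol (formylation, O-methylation, O-benzylation, Baeyer–Villiger), then the ethynyl ether via trichloroethylene; cyclobutenone from but-2-yn-1-ol and dichloroketene; ring A by benzannulation; C8a carbon oxidised to the ester; pyranone ring closed last; debenzylation.
- Stereochemistry: the target has no stereocentre; the E-dichlorovinyl ether and the transient quaternary carbon of the annulation are erased on the way.

Key step: step 10

Remark: but-2-yn-1-ol, trichloroethylene, trichloroacetyl chloride and N-methoxy-N-methylhexanamide are taken as purchased materials.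

**Route**

Step 1
Reactants: 1 olivetol
Product: 3 2,4-dihydroxy-6-pentylbenzaldehyde, via iminium chloride 2 (not isolated)
Conditions: POCl3, DMF, 0 °C to rt; then H2O, 50 °C
Reagents that add atoms: N,N-dimethylformamide, CN(C)C=O (formyl carbon); water, O (aldehyde oxygen); phosphoryl chloride, O=P(Cl)(Cl)Cl (chloride of 2 only)
Why: Vilsmeier–Haack formylation of a 5-alkylresorcinol should go para to one hydroxyl and ortho to the other, next to the alkyl group, rather than to the crowded carbon between the two hydroxyls, as is usual for orcinol-type substrates.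

Step 2
Reactants: 3 2,4-dihydroxy-6-pentylbenzaldehyde
Product: 4 2-hydroxy-4-methoxy-6-pentylbenzaldehyde
Conditions: MeI (1.05 equiv), K2CO3, acetone, rt
Reagents that add atoms: iodomethane, CI
Why: Williamson etherification should select the more acidic para hydroxyl, because the ortho hydroxyl is tied up in a hydrogen bond to the aldehyde.

Step 3
Reactants: 4 2-hydroxy-4-methoxy-6-pentylbenzaldehyde
Product: 5 2-(benzyloxy)-4-methoxy-6-pentylbenzaldehyde
Conditions: BnBr, K2CO3, DMF, 60 °C
Reagents that add atoms: benzyl bromide, BrCc1ccccc1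
Why: Williamson benzylation of the remaining chelated phenol under more forcing conditions installs the group that is later removed together with the ring A benzyl ether.

Step 4
Reactants: 5 2-(benzyloxy)-4-methoxy-6-pentylbenzaldehyde
Product: 7 2-(benzyloxy)-4-methoxy-6-pentylphenol, via aryl formate 6 (not isolated)
Conditions: mCPBA, CH2Cl2, 0 °C to rt; then K2CO3 (cat.), MeOH, rt
Reagents that add atoms: 3-chloroperoxybenzoic acid, OOC(=O)c1cccc(Cl)c1
Why: Baeyer–Villiger (Dakin-type) oxidation of an electron-rich benzaldehyde proceeds with migration of the dialkoxyaryl group to give the formate, and mild methanolysis then frees the phenol, so the formyl group serves as a placeholder for the ether oxygen of ring B.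

Step 5
Reactants: 7 2-(benzyloxy)-4-methoxy-6-pentylphenol; 8 trichloroethylene
Product: 10 1-(benzyloxy)-2-{[(E)-1,2-dichloroethenyl]oxy}-5-methoxy-3-pentylbenzene, via dichloroacetylene 9 (not isolated)
Conditions: K2CO3, DMF, 70 °C
Reagents that add atoms: none
Why: Base-induced dehydrochlorination of trichloroethylene gives dichloroacetylene, to which the phenoxide adds anti (nucleophilic addition to a haloalkyne), and the slender sp electrophile should tolerate the two ortho substituents of the phenol.

Step 6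
Reactants: 10 1-(benzyloxy)-2-{[(E)-1,2-dichloroethenyl]oxy}-5-methoxy-3-pentylbenzene
Product: 13 1-(benzyloxy)-2-(ethynyloxy)-5-methoxy-3-pentylbenzene, via chloroethynyl ether 11 (not isolated), via lithium acetylide 12 (not isolated)
Conditions: n-BuLi (2.3 equiv), Et2O, −78 to −40 °C; then H2O, −78 °C; used at once as a toluene solution
Reagents that add atoms: none
Why: n-BuLi dehydrochlorinates the dichlorovinyl ether to the chloroalkyne and then exchanges lithium for chlorine (the dichlorovinyl ether route to ynol ethers), and cold protonation releases the terminal ethynyl ether, which the two ortho substituents should shield from self-condensation.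

Step 7
Reactants: 14 but-2-yn-1-ol
Product: 15 (but-2-yn-1-yloxy)tri(propan-2-yl)silane
Conditions: i-Pr3SiCl, imidazole, DMF, rt
Reagents that add atoms: chlorotri(propan-2-yl)silane, CC(C)[Si](Cl)(C(C)C)C(C)C
Why: Standard silylation of a primary propargylic alcohol, with the bulky triisopropylsilyl group chosen to survive ZnCl2, acetic acid and carbonate base in later steps.

Step 8
Reactants: 15 (but-2-yn-1-yloxy)tri(propan-2-yl)silane; 16 trichloroacetyl chloride
Product: 18 4,4-dichloro-3-methyl-2-({[tri(propan-2-yl)silyl]oxy}methyl)cyclobut-2-en-1-one, via dichloroketene 17 (not isolated)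
Conditions: Zn(Cu) couple, Et2O/DME, slow addition of 16, rt to 35 °C
Reagents that add atoms: none
Why: In this ketene–alkyne (2+2) cycloaddition the ketene carbonyl carbon should bond to the alkyne carbon bearing CH2OSi and the CCl2 carbon to the methyl-bearing carbon, which supports the developing positive charge better and is less hindered, so methyl ends on C3 and the oxygenated carbon on C2.

Step 9
Reactants: 18 4,4-dichloro-3-methyl-2-({[tri(propan-2-yl)silyl]oxy}methyl)cyclobut-2-en-1-one
Product: 19 3-methyl-2-({[tri(propan-2-yl)silyl]oxy}methyl)cyclobut-2-en-1-one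
Conditions: Zn dust, AcOH, TMEDA, EtOH, 0 °C to rt
Reagents that add atoms: none
Why: Zinc reductive dechlorination of the α,α-dichloroketone in amine-buffered acetic acid removes both chlorines without moving the ring double bond or cleaving the silyl ether.

Step 10
Reactants: 13 1-(benzyloxy)-2-(ethynyloxy)-5-methoxy-3-pentylbenzene; 19 3-methyl-2-({[tri(propan-2-yl)silyl]oxy}methyl)cyclobut-2-en-1-one
Product: 24 3-[2-(benzyloxy)-4-methoxy-6-pentylphenoxy]-5-methyl-4-({[tri(propan-2-yl)silyl]oxy}methyl)phenol, via vinylketene 20 (not isolated), via vinylcyclobutenone 21 (not isolated), via dienylketene 22 (not isolated), via cyclohexadienone 23 (not isolated)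
Conditions: 19 (1.3 equiv), toluene, 80 °C, then 110 °C
Reagents that add atoms: none
Why: Heating opens cyclobutenone 19 by four-electron electrocyclic ring opening to vinylketene 20, which adds (2+2) to the electron-rich alkyne of 13 to give 4-vinylcyclobutenone 21; a second four-electron opening gives dienylketene 22, six-electron electrocyclization gives cyclohexadienone 23, and tautomerization delivers phenol 24. The closest known reaction type is the Danheiser benzannulation of 2,3-dialkylcyclobutenones with alkoxyalkynes to give resorcinol monoethers. Ring A is the only ring formed, and it closes by the 6π electrocyclization that makes C5–C6 after the (2+2) step has made C6–C7 and C8–C8a. No stereocentre is created, since the quaternary carbon of racemic 21 becomes aromatic C8a. The one selectivity needed is regiochemical, aryloxy meta to the new hydroxyl, and it is secured by the oxygen-induced polarization of the ynol ether, whose unsubstituted carbon bonds to the ketene carbonyl carbon, so the CH2OSi carbon of 19 lands on C8a and its methyl on C4a. The two ortho substituents of the aryl group and the absence of β-hydrogens should protect the ynol ether from self-condensation and retro-ene loss at 80–110 °C.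

Step 11
Reactants: 24 3-[2-(benzyloxy)-4-methoxy-6-pentylphenoxy]-5-methyl-4-({[tri(propan-2-yl)silyl]oxy}methyl)phenol
Product: 25 ({4-(benzyloxy)-2-[2-(benzyloxy)-4-methoxy-6-pentylphenoxy]-6-methylphenyl}methoxy)tri(propan-2-yl)silane
Conditions: BnBr, K2CO3, DMF, rt
Reagents that add atoms: benzyl bromide, BrCc1ccccc1
Why: Williamson benzylation protects C6–OH for the base-mediated steps ahead and matches the ring B protecting group, so both can fall in one final operation.

Step 12
Reactants: 25 ({4-(benzyloxy)-2-[2-(benzyloxy)-4-methoxy-6-pentylphenoxy]-6-methylphenyl}methoxy)tri(propan-2-yl)silane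
Product: 26 {4-(benzyloxy)-2-[2-(benzyloxy)-4-methoxy-6-pentylphenoxy]-6-methylphenyl}methanol
Conditions: Bu4NF, THF, 0 °C to rt
Reagents that add atoms: none
Why: Fluoride-induced silyl ether cleavage frees the benzylic alcohol on C8a without touching benzyl, methyl or diaryl ethers.

Step 13
Reactants: 26 {4-(benzyloxy)-2-[2-(benzyloxy)-4-methoxy-6-pentylphenoxy]-6-methylphenyl}methanol
Product: 27 4-(benzyloxy)-2-[2-(benzyloxy)-4-methoxy-6-pentylphenoxy]-6-methylbenzaldehyde
Conditions: Dess–Martin periodinane, CH2Cl2, 0 °C to rt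
Reagents that add atoms: none
Why: Dess–Martin oxidation converts the electron-rich benzylic alcohol to the aldehyde under nearly neutral conditions and stops at that stage.

Step 14
Reactants: 27 4-(benzyloxy)-2-[2-(benzyloxy)-4-methoxy-6-pentylphenoxy]-6-methylbenzaldehyde
Product: 28 4-(benzyloxy)-2-[2-(benzyloxy)-4-methoxy-6-pentylphenoxy]-6-methylbenzoic acid
Conditions: NaClO2, NaH2PO4, 2-methylbut-2-ene, t-BuOH/H2O, rt
Reagents that add atoms: sodium chlorite, [Na+].[O-]Cl=O
Why: Pinnick oxidation takes the hindered aldehyde to the acid, and the alkene scavenger removes hypochlorous acid before it can chlorinate the electron-rich rings.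

Step 15
Reactants: 28 4-(benzyloxy)-2-[2-(benzyloxy)-4-methoxy-6-pentylphenoxy]-6-methylbenzoic acid
Product: 29 methyl 4-(benzyloxy)-2-[2-(benzyloxy)-4-methoxy-6-pentylphenoxy]-6-methylbenzoate
Conditions: MeI, K2CO3, DMF, rt
Reagents that add atoms: iodomethane, CI
Why: Carboxylate alkylation (SN2 on iodomethane) esterifies the di-ortho-substituted acid, for which Fischer esterification would be slow.

Step 16
Reactants: 29 methyl 4-(benzyloxy)-2-[2-(benzyloxy)-4-methoxy-6-pentylphenoxy]-6-methylbenzoate; 30 N-methoxy-N-methylhexanamide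
Product: 33 methyl 4-(benzyloxy)-2-[2-(benzyloxy)-4-methoxy-6-pentylphenoxy]-6-(2-oxoheptyl)benzoate, via benzylic lithium 31 (not isolated), via lithium hemiaminal 32 (not isolated)
Conditions: LiN(i-Pr)2 (1.2 equiv), THF, −78 °C; then 30 (1.5 equiv), −78 °C; then AcOH, −78 °C to rt
Reagents that add atoms: none
Why: Lateral lithiation of the o-toluate gives an ester-stabilised benzylic anion whose acylation by the Weinreb amide stops at the chelated tetrahedral adduct (Staunton–Weinreb-type toluate acylation), while the groups flanking the ester should suppress self-condensation.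

Step 17
Reactants: 33 methyl 4-(benzyloxy)-2-[2-(benzyloxy)-4-methoxy-6-pentylphenoxy]-6-(2-oxoheptyl)benzoate
Product: 34 6-(benzyloxy)-8-[2-(benzyloxy)-4-methoxy-6-pentylphenoxy]-3-pentyl-1H-isochromen-1-one
Conditions: TsOH·H2O (cat.), toluene, 80 °C
Reagents that add atoms: none
Why: Acid-catalysed enol lactonisation, in which the ketone enol oxygen attacks the neighbouring ester with loss of methanol, gives the conjugated isocoumarin and avoids the carbon-acylation pathway that strong base could open.

Step 18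
Reactants: 34 6-(benzyloxy)-8-[2-(benzyloxy)-4-methoxy-6-pentylphenoxy]-3-pentyl-1H-isochromen-1-one
Product: 35 6-hydroxy-8-(2-hydroxy-4-methoxy-6-pentylphenoxy)-3-pentyl-1H-isochromen-1-one
Conditions: BCl3, pentamethylbenzene, CH2Cl2, −78 °C; then MeOH
Reagents that add atoms: none
Why: BCl3 cleaves both aryl benzyl ethers at low temperature while pentamethylbenzene traps the benzyl cation (Friedel–Crafts scavenging), which should leave the unchelated methyl ether, the diaryl ether, the lactone and the C3–C4 double bond untouched.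

**Compound list**

1 | olivetol (5-pentylbenzene-1,3-diol) | CCCCCc1cc(O)cc(O)c1 | starting material
2 | N-[(2,4-dihydroxy-6-pentylphenyl)methylidene]-N-methylmethanaminium chloride | CCCCCc1cc(O)cc(O)c1C=[N+](C)C.[Cl-] | intermediate
3 | 2,4-dihydroxy-6-pentylbenzaldehyde | CCCCCc1cc(O)cc(O)c1C=O | intermediate
4 | 2-hydroxy-4-methoxy-6-pentylbenzaldehyde | CCCCCc1cc(OC)cc(O)c1C=O | intermediate
5 | 2-(benzyloxy)-4-methoxy-6-pentylbenzaldehyde | CCCCCc1cc(OC)cc(OCc2ccccc2)c1C=O | intermediate
6 | 2-(benzyloxy)-4-methoxy-6-pentylphenyl formate | CCCCCc1cc(OC)cc(OCc2ccccc2)c1OC=O | intermediate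
7 | 2-(benzyloxy)-4-methoxy-6-pentylphenol | CCCCCc1cc(OC)cc(OCc2ccccc2)c1O | intermediate
8 | trichloroethylene | ClC=C(Cl)Cl | starting material
9 | dichloroacetylene | ClC#CCl | intermediate
10 | 1-(benzyloxy)-2-{[(E)-1,2-dichloroethenyl]oxy}-5-methoxy-3-pentylbenzene | CCCCCc1cc(OC)cc(OCc2ccccc2)c1O/C(Cl)=C\Cl | intermediate
11 | 1-(benzyloxy)-2-[(chloroethynyl)oxy]-5-methoxy-3-pentylbenzene | CCCCCc1cc(OC)cc(OCc2ccccc2)c1OC#CCl | intermediate
12 | lithium [2-(benzyloxy)-4-methoxy-6-pentylphenoxy]acetylide | CCCCCc1cc(OC)cc(OCc2ccccc2)c1OC#C[Li] | intermediate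
13 | 1-(benzyloxy)-2-(ethynyloxy)-5-methoxy-3-pentylbenzene | CCCCCc1cc(OC)cc(OCc2ccccc2)c1OC#C | intermediate
14 | but-2-yn-1-ol | CC#CCO | starting material
15 | (but-2-yn-1-yloxy)tri(propan-2-yl)silane | CC#CCO[Si](C(C)C)(C(C)C)C(C)C | intermediate
16 | trichloroacetyl chloride | ClC(=O)C(Cl)(Cl)Cl | starting material
17 | dichloroketene | ClC(Cl)=C=O | intermediate
18 | 4,4-dichloro-3-methyl-2-({[tri(propan-2-yl)silyl]oxy}methyl)cyclobut-2-en-1-one | O=C1C(CO[Si](C(C)C)(C(C)C)C(C)C)=C(C)C1(Cl)Cl | intermediate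
19 | 3-methyl-2-({[tri(propan-2-yl)silyl]oxy}methyl)cyclobut-2-en-1-one | O=C1CC(C)=C1CO[Si](C(C)C)(C(C)C)C(C)C | intermediate
20 | 3-methyl-2-({[tri(propan-2-yl)silyl]oxy}methyl)buta-1,3-dien-1-one (vinylketene) | O=C=C(CO[Si](C(C)C)(C(C)C)C(C)C)C(C)=C | intermediate
21 | 3-[2-(benzyloxy)-4-methoxy-6-pentylphenoxy]-4-(prop-1-en-2-yl)-4-({[tri(propan-2-yl)silyl]oxy}methyl)cyclobut-2-en-1-one (racemic) | O=C1C=C(Oc2c(CCCCC)cc(OC)cc2OCc2ccccc2)C1(CO[Si](C(C)C)(C(C)C)C(C)C)C(C)=C | intermediate
22 | (3Z)-3-[2-(benzyloxy)-4-methoxy-6-pentylphenoxy]-5-methyl-4-({[tri(propan-2-yl)silyl]oxy}methyl)hexa-1,3,5-trien-1-one (dienylketene) | O=C=C/C(Oc1c(CCCCC)cc(OC)cc1OCc1ccccc1)=C(/CO[Si](C(C)C)(C(C)C)C(C)C)C(C)=C | intermediate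
23 | 3-[2-(benzyloxy)-4-methoxy-6-pentylphenoxy]-5-methyl-4-({[tri(propan-2-yl)silyl]oxy}methyl)cyclohexa-2,4-dien-1-one | O=C1C=C(Oc2c(CCCCC)cc(OC)cc2OCc2ccccc2)C(CO[Si](C(C)C)(C(C)C)C(C)C)=C(C)C1 | intermediate
24 | 3-[2-(benzyloxy)-4-methoxy-6-pentylphenoxy]-5-methyl-4-({[tri(propan-2-yl)silyl]oxy}methyl)phenol | CCCCCc1cc(OC)cc(OCc2ccccc2)c1Oc1cc(O)cc(C)c1CO[Si](C(C)C)(C(C)C)C(C)C | intermediate
25 | ({4-(benzyloxy)-2-[2-(benzyloxy)-4-methoxy-6-pentylphenoxy]-6-methylphenyl}methoxy)tri(propan-2-yl)silane | CCCCCc1cc(OC)cc(OCc2ccccc2)c1Oc1cc(OCc2ccccc2)cc(C)c1CO[Si](C(C)C)(C(C)C)C(C)C | intermediate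
26 | {4-(benzyloxy)-2-[2-(benzyloxy)-4-methoxy-6-pentylphenoxy]-6-methylphenyl}methanol | CCCCCc1cc(OC)cc(OCc2ccccc2)c1Oc1cc(OCc2ccccc2)cc(C)c1CO | intermediate
27 | 4-(benzyloxy)-2-[2-(benzyloxy)-4-methoxy-6-pentylphenoxy]-6-methylbenzaldehyde | CCCCCc1cc(OC)cc(OCc2ccccc2)c1Oc1cc(OCc2ccccc2)cc(C)c1C=O | intermediate
28 | 4-(benzyloxy)-2-[2-(benzyloxy)-4-methoxy-6-pentylphenoxy]-6-methylbenzoic acid | CCCCCc1cc(OC)cc(OCc2ccccc2)c1Oc1cc(OCc2ccccc2)cc(C)c1C(=O)O | intermediate
29 | methyl 4-(benzyloxy)-2-[2-(benzyloxy)-4-methoxy-6-pentylphenoxy]-6-methylbenzoate | CCCCCc1cc(OC)cc(OCc2ccccc2)c1Oc1cc(OCc2ccccc2)cc(C)c1C(=O)OC | intermediate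
30 | N-methoxy-N-methylhexanamide | CCCCCC(=O)N(C)OC | starting material
31 | methyl 4-(benzyloxy)-2-[2-(benzyloxy)-4-methoxy-6-pentylphenoxy]-6-(lithiomethyl)benzoate | CCCCCc1cc(OC)cc(OCc2ccccc2)c1Oc1cc(OCc2ccccc2)cc(C[Li])c1C(=O)OC | intermediate
32 | lithium alkoxide of methyl 4-(benzyloxy)-2-[2-(benzyloxy)-4-methoxy-6-pentylphenoxy]-6-{2-hydroxy-2-[methoxy(methyl)amino]heptyl}benzoate | CCCCCc1cc(OC)cc(OCc2ccccc2)c1Oc1cc(OCc2ccccc2)cc(CC(CCCCC)(O[Li])N(C)OC)c1C(=O)OC | intermediate
33 | methyl 4-(benzyloxy)-2-[2-(benzyloxy)-4-methoxy-6-pentylphenoxy]-6-(2-oxoheptyl)benzoate | CCCCCC(=O)Cc1cc(OCc2ccccc2)cc(Oc2c(CCCCC)cc(OC)cc2OCc2ccccc2)c1C(=O)OC | intermediate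
34 | 6-(benzyloxy)-8-[2-(benzyloxy)-4-methoxy-6-pentylphenoxy]-3-pentyl-1H-isochromen-1-one | CCCCCc1cc2cc(OCc3ccccc3)cc(Oc3c(OCc4ccccc4)cc(OC)cc3CCCCC)c2c(=O)o1 | intermediate
35 | 6-hydroxy-8-(2-hydroxy-4-methoxy-6-pentylphenoxy)-3-pentyl-1H-isochromen-1-one | CCCCCc1cc2cc(O)cc(Oc3c(O)cc(OC)cc3CCCCC)c2c(=O)o1 | target

**Totals and risks**

Total step count: 18. Longest linear sequence: 15 steps (steps 1–6, then 10–18).

Steps most likely to fail:

1. Step 10. Thermal oligomerisation of the terminal aryl ethynyl ether, or slow (2+2) union between the fully substituted ketene carbon and the aryloxy-bearing alkyne carbon, may outrun the annulation, and the product phenol may be acylated by unreacted vinylketene. The fallback sets out from phenol 7 and comes back at aldehyde 27, making the diaryl ether by nucleophilic aromatic substitution instead of on an sp carbon. Phenol 7 and 4-bromo-2-fluoro-6-methylbenzonitrile F1 (K2CO3, DMF, 90 °C) should give 2-[2-(benzyloxy)-4-methoxy-6-pentylphenoxy]-4-bromo-6-methylbenzonitrile F2, since fluoride ortho to the nitrile leaves far faster than bromide. Pd(OAc)2/t-BuBrettPhos-catalysed C–O coupling with benzyl alcohol (Cs2CO3, toluene, 90 °C) should then give 4-(benzyloxy)-2-[2-(benzyloxy)-4-methoxy-6-pentylphenoxy]-6-methylbenzonitrile F3. Reduction with i-Bu2AlH (toluene, −78 to 0 °C) and aqueous acid hydrolysis of the imine would deliver aldehyde 27.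

2. Step 8. Bonding of the ketene carbonyl carbon to the methyl-bearing alkyne carbon would give the regioisomeric cyclobutenone, and ZnCl2 with the acid chloride may strip the silyl ether. The fallback sets out from trichloroacetyl chloride 16 and comes back at cyclobutenone 19, fixing the regiochemistry with an ynol ether. Ethoxyethyne F4 is lithiated (n-BuLi, THF, −78 °C) and hydroxymethylated with paraformaldehyde to 3-ethoxyprop-2-yn-1-ol F5, which is silylated (i-Pr3SiCl, imidazole) to [(3-ethoxyprop-2-yn-1-yl)oxy]tri(propan-2-yl)silane F6. Dichloroketene 17 from 16 and Zn(Cu) can only add with the ethoxy-bearing carbon next to CCl2, giving 4,4-dichloro-3-ethoxy-2-({[tri(propan-2-yl)silyl]oxy}methyl)cyclobut-2-en-1-one F7. Zn/AcOH/TMEDA removes the chlorines to give 3-ethoxy-2-({[tri(propan-2-yl)silyl]oxy}methyl)cyclobut-2-en-1-one F8. MeLi adds 1,2 to give 3-ethoxy-1-methyl-2-({[tri(propan-2-yl)silyl]oxy}methyl)cyclobut-2-en-1-ol F9, and dilute aqueous HCl hydrolyses the enol ether with carbonyl transposition to 19.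

3. Step 6. The terminal ethynyl ether may be lost by oligomerisation during protonation, concentration and storage before it meets the cyclobutenone. The fallback sets out from lithium acetylide 12 and comes back at ethynyl ether 13, carrying the alkyne in a capped, storable form. Acetylide 12 is quenched with Me3SiCl to give {[2-(benzyloxy)-4-methoxy-6-pentylphenoxy]ethynyl}trimethylsilane F10, which can be purified and kept. The silyl group is removed with Bu4NF (wet THF, 0 °C) immediately before step 10 to release 13 in solution.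

**Further compounds**

F1 | step 10 | 4-bromo-2-fluoro-6-methylbenzonitrile | Cc1cc(Br)cc(F)c1C#N
F2 | step 10 | 2-[2-(benzyloxy)-4-methoxy-6-pentylphenoxy]-4-bromo-6-methylbenzonitrile | CCCCCc1cc(OC)cc(OCc2ccccc2)c1Oc1cc(Br)cc(C)c1C#N
F3 | step 10 | 4-(benzyloxy)-2-[2-(benzyloxy)-4-methoxy-6-pentylphenoxy]-6-methylbenzonitrile | CCCCCc1cc(OC)cc(OCc2ccccc2)c1Oc1cc(OCc2ccccc2)cc(C)c1C#N
F4 | step 8 | ethoxyethyne | CCOC#C
F5 | step 8 | 3-ethoxyprop-2-yn-1-ol | CCOC#CCO
F6 | step 8 | [(3-ethoxyprop-2-yn-1-yl)oxy]tri(propan-2-yl)silane | CCOC#CCO[Si](C(C)C)(C(C)C)C(C)C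
F7 | step 8 | 4,4-dichloro-3-ethoxy-2-({[tri(propan-2-yl)silyl]oxy}methyl)cyclobut-2-en-1-one | CCOC1=C(CO[Si](C(C)C)(C(C)C)C(C)C)C(=O)C1(Cl)Cl
F8 | step 8 | 3-ethoxy-2-({[tri(propan-2-yl)silyl]oxy}methyl)cyclobut-2-en-1-one | CCOC1=C(CO[Si](C(C)C)(C(C)C)C(C)C)C(=O)C1
F9 | step 8 | 3-ethoxy-1-methyl-2-({[tri(propan-2-yl)silyl]oxy}methyl)cyclobut-2-en-1-ol | CCOC1=C(CO[Si](C(C)C)(C(C)C)C(C)C)C(C)(O)C1
F10 | step 6 | {[2-(benzyloxy)-4-methoxy-6-pentylphenoxy]ethynyl}trimethylsilane | CCCCCc1cc(OC)cc(OCc2ccccc2)c1OC#C[Si](C)(C)C
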